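A direct plan would dimerise a dibenzylated gallacetophenone, condense the biaryl twice to the bis(2'-hydroxychalcone) A1, close both pyran rings at once to the bis(flav-3-ene) A2, oxygenate both C3=C4 bonds to the hexabenzyl tetrol A3 and debenzylate. Its weakest steps would be the twofold enantioselective pyran closure to A2 (an untried ion-pair cyclisation that carries both C2 centres); the acid equilibration at C4 of the symmetrical tetrol (no reagent can tell C4 from C4', so the 4R,4'S isomer would arise by statistics only, at the most advanced stage); and the final hydrogenolysis of six benzyl ethers beside two electron-rich benzylic carbinols, which Pd/C can cleave as well.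

Cuts: first C6–C6' (two monomers that differ only at C4), then C4–O of the 3,4-trans monomer (inversion of the all-cis one), then C2–H, C3–H and C4–H, back to one flat flavonol. Ring C arises first, as a 4-pyranone on a single ring A, is saturated in one operation, and the chromanes are joined last. Feature used: in the 4R half H-2, H-3 and H-4 of ring C share one face, so the planar C2=C3/C4=O unit can take them up at once; C4 (O1 ortho, O7 para) inverts alone; C6 (para to O1) alone takes bromine. No double ring closure, no chance event at C4, no hydrogenolysis.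

Key step: step 4

Abbreviations: TBS = tert-butyldimethylsilyl; TBSO = tert-butyldimethylsilyloxy; SINpEt·HBF4 = 1,3-bis[1-(naphthalen-1-yl)ethyl]-4,5-dihydroimidazolium tetrafluoroborate (precursor of the chiral N-heterocyclic carbene, NHC).
Remark: the sense of induction of the carbene ligand in step 4 cannot be predicted with certainty; the ligand antipode is to be chosen in a trial run so that the (2R,3R,4R) alcohol results.

Step 1
Reactants: 1 1-(2-hydroxy-3,4-dimethoxyphenyl)ethanone; 2 4-methoxybenzaldehyde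
Product: 4 3-hydroxy-7,8-dimethoxy-2-(4-methoxyphenyl)-4H-chromen-4-one, via chalcone 3 (not isolated)
Conditions: KOH (50% aq), EtOH, rt, 24 h; then 30% H2O2, 0 °C to rt; HCl to pH 3
Reagents that add atoms: hydrogen peroxide, OO
Why: Claisen–Schmidt condensation gives the 2'-hydroxychalcone 3, which alkaline hydrogen peroxide turns into the flavonol by the Algar–Flynn–Oyamada reaction, and since the chalcone has no 6'-substituent the flavonol and not the aurone is expected; no stereocentre is formed.

Step 2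
Reactants: 4 3-hydroxy-7,8-dimethoxy-2-(4-methoxyphenyl)-4H-chromen-4-one
Product: 5 3,7,8-trihydroxy-2-(4-hydroxyphenyl)-4H-chromen-4-one
Conditions: BBr3 (8 equiv), CH2Cl2, −78 °C to rt; MeOH, then H2O
Reagents that add atoms: none
Why: Lewis acid ether cleavage (O–B complexation, bromide attack on methyl) frees the three phenols at the one stage where the molecule is flat, aromatic and free of acid-labile sp3 centres.

Step 3
Reactants: 5 3,7,8-trihydroxy-2-(4-hydroxyphenyl)-4H-chromen-4-one
Product: 6 3,7,8-tris(TBSO)-2-[4-(TBSO)phenyl]-4H-chromen-4-one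
Conditions: TBSCl (6 equiv), imidazole (12 equiv), DMF, rt to 40 °C
Reagents that add atoms: tert-butyldimethylsilyl chloride, CC(C)(C)[Si](C)(C)Cl
Why: Imidazole-mediated silylation of the three phenols and of the enolic 3-OH gives a lipophilic, non-chelating substrate for the hydrogenation and installs the only protecting groups the route still needs, all removable by fluoride near neutral pH.

Step 4
Reactants: 6 3,7,8-tris(TBSO)-2-[4-(TBSO)phenyl]-4H-chromen-4-one
Product: 8 (2R,3R,4R)-3,7,8-tris(TBSO)-2-[4-(TBSO)phenyl]chroman-4-ol, via flavanone 7 (not isolated)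
Conditions: Ru(cod)(2-methylallyl)2 (5 mol %), SINpEt·HBF4 (one antipode, 10 mol %), KOt-Bu (10 mol %), n-hexane, 70 °C; then 6, H2 (100 bar), toluene, 40 °C
Reagents that add atoms: none
Why: Proposed new method: the ruthenium hydride formed from Ru(cod)(2-methylallyl)2, the chiral carbene and H2 should add H2 syn across the C2=C3 bond of the planar 4-pyranone on the enantioface left open by the two naphthylethyl groups, giving the 2,3-cis flavanone 7, whose C4 carbonyl the same hydride then reduces. The closest known reactions are the Ru–NHC-catalysed asymmetric hydrogenation of flavones to cis-flavan-4-ols and the heterogeneous hydrogenation of flavonols to racemic 2,3-cis-3,4-cis-flavan-3,4-diols; what is new is the tetrasubstituted, 3-silyloxylated C2=C3 bond. No ring is closed in this step: ring C, made flat in step 1, is only saturated, so no mode of closure has to be chosen. C2 and C3 are set together by the catalyst (enantioface) and by the syn addition (cis), and C4 by the substrate, because hydride reaches the carbonyl of 7 from the face anti to the axial 3-silyloxy group and the 2-aryl group, which places the aryl group and both ring C oxygens on one side (2R,3R,4R). The step needs C=C reduction before C=O reduction, reduction of 7 faster than its epimerisation at C3, and an intact benzylic C4–O bond; the aprotic, essentially base-free medium, the silylated (non-chelating) 3-oxygen and a homogeneous ruthenium catalyst that does not hydrogenolyse benzylic alcohols should secure this.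

Step 5
Reactants: 8 (2R,3R,4R)-3,7,8-tris(TBSO)-2-[4-(TBSO)phenyl]chroman-4-ol
Product: 9 (2R,3R,4R)-6-bromo-3,7,8-tris(TBSO)-2-[4-(TBSO)phenyl]chroman-4-ol
Conditions: NBS (1.05 equiv), MeCN, −20 to 0 °C, dark
Reagents that add atoms: N-bromosuccinimide, O=C1CCC(=O)N1Br
Why: Electrophilic aromatic bromination, in which C6 is the only free carbon of ring A that is para to the ring oxygen O1 and ortho to the 7-silyloxy group, C5 is screened by the peri C4 carbinol, and the mono-oxygenated ring B is far less activated, so one equivalent of NBS should brominate C6 only.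

Step 6
Reactants: 9 (2R,3R,4R)-6-bromo-3,7,8-tris(TBSO)-2-[4-(TBSO)phenyl]chroman-4-ol (the portion meant for the 4'S half)
Product: 11 (2R,3R,4S)-6-bromo-3,7,8-tris(TBSO)-2-[4-(TBSO)phenyl]chroman-4-ol, via formate 10 (not isolated)
Conditions: HCO2H (3 equiv), PPh3 (3 equiv), DIAD (3 equiv), toluene, −20 to 0 °C; then NH3 (2 M in MeOH), 0 °C
Reagents that add atoms: formic acid, O=CO
Why: Mitsunobu inversion in which formate displaces the 4-alkoxyphosphonium group from the face anti to both the axial 3-silyloxy group and the 2-aryl group, so that SN2 attack and any SN1 leakage through the O1/O7-stabilised C4 cation converge on the 3,4-trans formate 10, whose labile formyl group ammonia then removes by acyl–oxygen cleavage with retention, sparing the aryl silyl ethers.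

Step 7
Reactants: 11 (2R,3R,4S)-6-bromo-3,7,8-tris(TBSO)-2-[4-(TBSO)phenyl]chroman-4-ol
Product: 12 (2R,3R,4S)-3,7,8-tris(TBSO)-2-[4-(TBSO)phenyl]-6-(4,4,5,5-tetramethyl-1,3,2-dioxaborolan-2-yl)chroman-4-ol
Conditions: B2pin2 (1.5 equiv), PdCl2(dppf) (5 mol %), KOAc (3 equiv), 1,4-dioxane, 85 °C
Reagents that add atoms: bis(pinacolato)diboron, CC1(C)OB(OC1(C)C)B1OC(C)(C)C(C)(C)O1
Why: Miyaura borylation (oxidative addition of the aryl bromide to zerovalent palladium, acetate-assisted transmetalation with B2pin2, reductive elimination), to which the free secondary carbinol and the silyl ethers are inert under the weak base KOAc.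

Step 8
Reactants: 9 (2R,3R,4R)-6-bromo-3,7,8-tris(TBSO)-2-[4-(TBSO)phenyl]chroman-4-ol (the remaining portion); 12 (2R,3R,4S)-6-boryl-3,7,8-tris(TBSO)-2-[4-(TBSO)phenyl]chroman-4-ol (1.2 equiv)
Product: 13 (2R,2'R,3R,3'R,4R,4'S)-3,3',7,7',8,8'-hexakis(TBSO)-2,2'-bis[4-(TBSO)phenyl]-6,6'-bichromane-4,4'-diol
Conditions: Pd(OAc)2 (5 mol %), SPhos (10 mol %), K3PO4 (3 equiv), toluene–H2O 10:1, 60 °C, degassed
Reagents that add atoms: none
Why: Suzuki–Miyaura cross-coupling with SPhos, a ligand suited to electron-rich, ortho-substituted partners; as one partner carries only bromine and the other only boron, the 4R half and the 4'S half are joined without statistical homodimer, and the biaryl axis, with one ortho substituent on each ring, should give no separable atropisomers.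

Step 9
Reactants: 13 (2R,2'R,3R,3'R,4R,4'S)-octasilylated 6,6'-bichromane-4,4'-diol
Product: 14 (2R,2'R,3R,3'R,4R,4'S)-2,2'-bis(4-hydroxyphenyl)-6,6'-bichromane-3,3',4,4',7,7',8,8'-octol (CNP0121763.1)
Conditions: n-Bu4NF (16 equiv), AcOH (16 equiv), THF, 0 °C to rt, argon; Sephadex LH-20 (EtOH)
Reagents that add atoms: none
Why: Fluoride cleaves the six aryl and two secondary alkyl silyl ethers through pentacoordinate silicates while the acetic acid buffer keeps the medium near neutral, so neither phenolate-driven quinone methide formation nor acid ionisation can scramble the C4 carbinols, and no hydrogenolysis is involved.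

Compound list
1 | 1-(2-hydroxy-3,4-dimethoxyphenyl)ethanone | CC(=O)c1ccc(OC)c(OC)c1O | starting material
2 | 4-methoxybenzaldehyde | COc1ccc(C=O)cc1 | starting material
3 | (E)-1-(2-hydroxy-3,4-dimethoxyphenyl)-3-(4-methoxyphenyl)prop-2-en-1-one | COc1ccc(/C=C/C(=O)c2ccc(OC)c(OC)c2O)cc1 | intermediate
4 | 3-hydroxy-7,8-dimethoxy-2-(4-methoxyphenyl)-4H-chromen-4-one | COc1ccc(-c2oc3c(OC)c(OC)ccc3c(=O)c2O)cc1 | intermediate
5 | 3,7,8-trihydroxy-2-(4-hydroxyphenyl)-4H-chromen-4-one | Oc1ccc(-c2oc3c(O)c(O)ccc3c(=O)c2O)cc1 | intermediate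
6 | 3,7,8-tris(tert-butyldimethylsilyloxy)-2-[4-(tert-butyldimethylsilyloxy)phenyl]-4H-chromen-4-one | CC(C)(C)[Si](C)(C)Oc1ccc(-c2oc3c(O[Si](C)(C)C(C)(C)C)c(O[Si](C)(C)C(C)(C)C)ccc3c(=O)c2O[Si](C)(C)C(C)(C)C)cc1 | intermediate
7 | (2R,3S)-3,7,8-tris(tert-butyldimethylsilyloxy)-2-[4-(tert-butyldimethylsilyloxy)phenyl]chroman-4-one (2,3-cis) | CC(C)(C)[Si](C)(C)Oc1ccc([C@H]2Oc3c(ccc(O[Si](C)(C)C(C)(C)C)c3O[Si](C)(C)C(C)(C)C)C(=O)[C@H]2O[Si](C)(C)C(C)(C)C)cc1 | intermediate
8 | (2R,3R,4R)-3,7,8-tris(tert-butyldimethylsilyloxy)-2-[4-(tert-butyldimethylsilyloxy)phenyl]chroman-4-ol (2,3-cis-3,4-cis) | CC(C)(C)[Si](C)(C)Oc1ccc([C@H]2Oc3c(ccc(O[Si](C)(C)C(C)(C)C)c3O[Si](C)(C)C(C)(C)C)[C@@H](O)[C@H]2O[Si](C)(C)C(C)(C)C)cc1 | intermediate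
9 | (2R,3R,4R)-6-bromo-3,7,8-tris(tert-butyldimethylsilyloxy)-2-[4-(tert-butyldimethylsilyloxy)phenyl]chroman-4-ol | CC(C)(C)[Si](C)(C)Oc1ccc([C@H]2Oc3c(cc(Br)c(O[Si](C)(C)C(C)(C)C)c3O[Si](C)(C)C(C)(C)C)[C@@H](O)[C@H]2O[Si](C)(C)C(C)(C)C)cc1 | intermediate
10 | (2R,3S,4S)-6-bromo-3,7,8-tris(tert-butyldimethylsilyloxy)-2-[4-(tert-butyldimethylsilyloxy)phenyl]chroman-4-yl formate (2,3-cis-3,4-trans) | CC(C)(C)[Si](C)(C)Oc1ccc([C@H]2Oc3c(cc(Br)c(O[Si](C)(C)C(C)(C)C)c3O[Si](C)(C)C(C)(C)C)[C@H](OC=O)[C@H]2O[Si](C)(C)C(C)(C)C)cc1 | intermediate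
11 | (2R,3R,4S)-6-bromo-3,7,8-tris(tert-butyldimethylsilyloxy)-2-[4-(tert-butyldimethylsilyloxy)phenyl]chroman-4-ol (2,3-cis-3,4-trans) | CC(C)(C)[Si](C)(C)Oc1ccc([C@H]2Oc3c(cc(Br)c(O[Si](C)(C)C(C)(C)C)c3O[Si](C)(C)C(C)(C)C)[C@H](O)[C@H]2O[Si](C)(C)C(C)(C)C)cc1 | intermediate
12 | (2R,3R,4S)-3,7,8-tris(tert-butyldimethylsilyloxy)-2-[4-(tert-butyldimethylsilyloxy)phenyl]-6-(4,4,5,5-tetramethyl-1,3,2-dioxaborolan-2-yl)chroman-4-ol | CC(C)(C)[Si](C)(C)Oc1ccc([C@H]2Oc3c(cc(B4OC(C)(C)C(C)(C)O4)c(O[Si](C)(C)C(C)(C)C)c3O[Si](C)(C)C(C)(C)C)[C@H](O)[C@H]2O[Si](C)(C)C(C)(C)C)cc1 | intermediate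
13 | (2R,2'R,3R,3'R,4R,4'S)-3,3',7,7',8,8'-hexakis(tert-butyldimethylsilyloxy)-2,2'-bis[4-(tert-butyldimethylsilyloxy)phenyl]-6,6'-bichromane-4,4'-diol | CC(C)(C)[Si](C)(C)Oc1ccc([C@H]2Oc3c(cc(-c4cc5c(c(O[Si](C)(C)C(C)(C)C)c4O[Si](C)(C)C(C)(C)C)O[C@H](c4ccc(O[Si](C)(C)C(C)(C)C)cc4)[C@H](O[Si](C)(C)C(C)(C)C)[C@H]5O)c(O[Si](C)(C)C(C)(C)C)c3O[Si](C)(C)C(C)(C)C)[C@@H](O)[C@H]2O[Si](C)(C)C(C)(C)C)cc1 | intermediate
14 | (2R,2'R,3R,3'R,4R,4'S)-2,2'-bis(4-hydroxyphenyl)-6,6'-bichromane-3,3',4,4',7,7',8,8'-octol | Oc1ccc([C@H]2Oc3c(cc(-c4cc5c(c(O)c4O)O[C@H](c4ccc(O)cc4)[C@H](O)[C@H]5O)c(O)c3O)[C@@H](O)[C@H]2O)cc1 | target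

Total step count: 9. Longest linear sequence: 9 steps (1 → 4 → 5 → 6 → 8 → 9 → 11 → 12 → 13 → 14). Bromide 9 serves both as the electrophile of step 8 and, after steps 6 and 7, as the source of the nucleophile.

Steps most likely to fail

Step 4 (Proposed new method). Hydrogen uptake at the tetrasubstituted, silyloxy-flanked C2=C3 bond may be slow or absent, the enantioface discrimination may be weak, or flavanone 7 may epimerise at C3 before it is reduced. The fallback sets out from 6 and comes back at 8. Hydrogenation of 6 over Raney Ni (washed to neutrality; H2 80 bar, EtOAc, 60 °C) is the heterogeneous reduction known to turn flavonols into racemic 2,3-cis-3,4-cis diols. It should give 8 as the racemate, that is together with its mirror image (2S,3S,4S)-3,7,8-tris(tert-butyldimethylsilyloxy)-2-[4-(tert-butyldimethylsilyloxy)phenyl]chroman-4-ol F1. Preparative chromatography on a cellulose tris(3,5-dimethylphenylcarbamate) phase would then return 8. Catalyst control is thus replaced by resolution at an early, inexpensive stage.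

Step 8. The electron-rich boronate may lose boron by protodeboronation, and transmetalation may be slow between two partners that each carry a bulky silyloxy group next to the reacting carbon, so that homocoupling competes. The fallback sets out from 11 and comes back at 13. Stannylation of 11 with hexamethylditin (Pd(PPh3)4, toluene, 100 °C) should give the arylstannane (2R,3R,4S)-3,7,8-tris(tert-butyldimethylsilyloxy)-2-[4-(tert-butyldimethylsilyloxy)phenyl]-6-(trimethylstannyl)chroman-4-ol F2. Stille coupling of this stannane with 9 (Pd(PPh3)4, CuI, CsF, DMF, 45 °C) should give 13. The union then runs without base and water, on which the loss of boron depends, and through a tin-to-copper transmetalation instead of a boronate.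

Step 6. The Mitsunobu betaine may fail to activate the carbinol beside the axial 3-silyloxy group, or the phosphonium ion may ionise and lose H-3 or suffer silyl migration instead of being substituted. The fallback sets out from 9 and comes back at 11. It is the acid-catalysed epimerisation known for 2,3-cis-3,4-cis flavan-3,4-diols, which go over to their 3,4-trans isomers in aqueous acid (10-camphorsulfonic acid, 5 mol %, THF–H2O 4:1, rt). Water should capture the C4 cation on the face anti to the 3-silyloxy and 2-aryl groups; the reaction is stopped at partial conversion, 11 is separated, and unchanged 9 is resubmitted. This fallback forms no compound outside the list (F0).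

Further compounds
F1 | step 4 | (2S,3S,4S)-3,7,8-tris(tert-butyldimethylsilyloxy)-2-[4-(tert-butyldimethylsilyloxy)phenyl]chroman-4-ol (enantiomer of 8) | CC(C)(C)[Si](C)(C)Oc1ccc([C@@H]2Oc3c(ccc(O[Si](C)(C)C(C)(C)C)c3O[Si](C)(C)C(C)(C)C)[C@H](O)[C@@H]2O[Si](C)(C)C(C)(C)C)cc1
F2 | step 8 | (2R,3R,4S)-3,7,8-tris(tert-butyldimethylsilyloxy)-2-[4-(tert-butyldimethylsilyloxy)phenyl]-6-(trimethylstannyl)chroman-4-ol | CC(C)(C)[Si](C)(C)Oc1ccc([C@H]2Oc3c(cc([Sn](C)(C)C)c(O[Si](C)(C)C(C)(C)C)c3O[Si](C)(C)C(C)(C)C)[C@H](O)[C@H]2O[Si](C)(C)C(C)(C)C)cc1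
F0 | step 6 | none | none
A1 | direct plan | (2E,2'E)-1,1'-[2,2',3,3'-tetrakis(benzyloxy)-4,4'-dihydroxybiphenyl-5,5'-diyl]bis{3-[4-(benzyloxy)phenyl]prop-2-en-1-one} | O=C(/C=C/c1ccc(OCc2ccccc2)cc1)c1cc(-c2cc(C(=O)/C=C/c3ccc(OCc4ccccc4)cc3)c(O)c(OCc3ccccc3)c2OCc2ccccc2)c(OCc2ccccc2)c(OCc2ccccc2)c1O
A2 | direct plan | (2S,2'S)-7,7',8,8'-tetrakis(benzyloxy)-2,2'-bis[4-(benzyloxy)phenyl]-2H,2'H-6,6'-bichromene | c1ccccc1COc1ccc([C@H]2Oc3c(cc(-c4cc5c(c(OCc6ccccc6)c4OCc4ccccc4)O[C@H](c4ccc(OCc6ccccc6)cc4)C=C5)c(OCc4ccccc4)c3OCc3ccccc3)C=C2)cc1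
A3 | direct plan | (2R,2'R,3R,3'R,4R,4'S)-7,7',8,8'-tetrakis(benzyloxy)-2,2'-bis[4-(benzyloxy)phenyl]-6,6'-bichromane-3,3',4,4'-tetrol | c1ccccc1COc1ccc([C@H]2Oc3c(cc(-c4cc5c(c(OCc6ccccc6)c4OCc4ccccc4)O[C@H](c4ccc(OCc6ccccc6)cc4)[C@H](O)[C@H]5O)c(OCc4ccccc4)c3OCc3ccccc3)[C@@H](O)[C@H]2O)cc1
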